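The cyclohexene ring (C1 with the methyl group, C2, C3 with the chalcone aryl ring, C4 with the aroyl group, C5 with the resorcinol ring, C6) is not closed at its final size: it is grown by two atoms from a cyclobutane that holds C1, C4, C5 and C6. The key step exploits that C4 is the α-carbon of the aryl ketone and that C1–C2–C3 is an aryl-terminated allyl unit: zerovalent palladium ionises the strained C1–C4 bond of a 1-methyl-1-styryl-2-aroyl-3-arylcyclobutane and the tethered enolate recloses at C3. This single operation forms the C3–C4 bond, the C1=C2 alkene and the C3 and C4 stereocentres by chirality transfer from C1 and C5.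

Key step: step 17

Assumption: compounds 9 and 22 are taken as purchasable; the sense of induction of the chiral lithium amide in step 4 is taken as drawn, and the enantiomeric amide would be used if the first run proved it opposite.

Shorthand in names: MOM = methoxymethyl; ArB = 2,4-bis(methoxymethoxy)phenyl; ArK = 2,4-bis(methoxymethoxy)-3-[(E)-3-methylbut-1-en-1-yl]phenyl; ArC = 2,6-bis(methoxymethoxy)-3-{(E)-3-[4-(methoxymethoxy)phenyl]prop-2-enoyl}phenyl. The labels C1–C6 are the ring atoms of the target cyclohexene (C1 methyl-bearing, C3 ArC-bearing, C4 aroyl-bearing, C5 ArB-bearing) and are kept for the same atoms in the cyclobutanes.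

Step 1
Reactants: 1 2,4-dihydroxybenzaldehyde
Product: 2 2,4-bis(methoxymethoxy)benzaldehyde
Conditions: NaH, MOMCl, DMF, 0 °C to rt
Reagents that add atoms: chloromethyl methyl ether, COCCl
Why: Double Williamson O-alkylation of the sodium phenoxides (MOM acetal protection) should mask both phenols for the organometallic steps ahead; no stereocentre is formed.

Step 2
Reactants: 2 2,4-bis(methoxymethoxy)benzaldehyde
Product: 3 1-ethenyl-2,4-bis(methoxymethoxy)benzene
Conditions: Ph3PCH3Br, KOt-Bu, THF, 0 °C to rt
Reagents that add atoms: methyltriphenylphosphonium bromide, C[P+](c1ccccc1)(c1ccccc1)c1ccccc1.[Br-]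
Why: Wittig methylenation with the unstabilised ylide should give the electron-rich styrene that supplies C5 and C6.

Step 3
Reactants: 3 1-ethenyl-2,4-bis(methoxymethoxy)benzene
Product: 5 3-ArB-cyclobutan-1-one, via dichlorocyclobutanone 4 (not isolated)
Conditions: Cl3CCOCl, Zn–Cu couple, Et2O/DME, rt; then Zn, AcOH, rt
Reagents that add atoms: trichloroacetyl chloride, O=C(Cl)C(Cl)(Cl)Cl
Why: Dichloroketene made in the flask should add to the styrene in a regioselective thermal [2+2] ketene–alkene cycloaddition (carbonyl carbon to the CH2 terminus) and zinc/acetic acid then removes both chlorines, giving the achiral cyclobutanone whose carbonyl carbon is the future C1.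

Step 4
Reactants: 5 3-ArB-cyclobutan-1-one
Product: 6 (S)-[(3-ArB-cyclobut-1-en-1-yl)oxy]trimethylsilane
Conditions: (R,R)-bis(1-phenylethyl)amine, n-BuLi, THF, −78 °C; then Me3SiCl and 5, −100 °C
Reagents that add atoms: chlorotrimethylsilane, C[Si](C)(C)Cl
Why: Enantioselective deprotonation of the prochiral 3-substituted cyclobutanone by a C2-symmetric chiral lithium amide with internal silyl quench (a known desymmetrisation of this ketone class) should distinguish the enantiotopic α-methylenes and so make the aryl-bearing carbon the stereocentre C5 (S) on which all later stereocontrol rests.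

Step 5
Reactants: 1 2,4-dihydroxybenzaldehyde
Product: 7 2,4-dihydroxy-3-iodobenzaldehyde
Conditions: I2, HIO3, EtOH/H2O, 35 °C
Reagents that add atoms: iodine, II; iodic acid, O[I](=O)=O
Why: Electrophilic aromatic iodination should occur at the doubly activated position between the two hydroxyl groups (the 5-iodo isomer being the by-product to remove), placing the handle for the side chain.

Step 6
Reactants: 7 2,4-dihydroxy-3-iodobenzaldehyde
Product: 8 3-iodo-2,4-bis(methoxymethoxy)benzaldehyde
Conditions: NaH, MOMCl, DMF, 0 °C to rt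
Reagents that add atoms: chloromethyl methyl ether, COCCl
Why: Williamson O-alkylation (MOM protection) of both phenoxides, the hindered chelated one included, should proceed under NaH activation.

Step 7
Reactants: 8 3-iodo-2,4-bis(methoxymethoxy)benzaldehyde; 9 (E)-4,4,5,5-tetramethyl-2-(3-methylbut-1-en-1-yl)-1,3,2-dioxaborolane
Product: 10 2,4-bis(methoxymethoxy)-3-[(E)-3-methylbut-1-en-1-yl]benzaldehyde (ArK–CHO)
Conditions: Pd(OAc)2, SPhos, K3PO4, toluene/H2O, 80 °C
Reagents that add atoms: none
Why: Suzuki–Miyaura coupling of the doubly ortho-substituted aryl iodide with the (E)-alkenylboronate (bulky biarylphosphine ligand) should install the side chain with retention of alkene geometry.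

Step 8
Reactants: 6 (S)-[(3-ArB-cyclobut-1-en-1-yl)oxy]trimethylsilane; 10 ArK–CHO
Product: 13 (2E,3R)-3-ArB-2-[(ArK)methylidene]cyclobutan-1-one, via aldol adduct 11 (not isolated), via mesylate 12 (not isolated)
Conditions: MeLi, THF, 0 °C then −78 °C; 10, −78 °C; MsCl, −78 to 0 °C; DBU, rt
Reagents that add atoms: none
Why: Methyllithium cleaves the silyl enol ether to the regio-defined lithium enolate, whose directed aldol addition to 10 followed by mesylation and E1cB elimination (aldol condensation) should give the 2-arylidene ketone; the enolate regiochemistry fixed in step 4 keeps C5 configured and the alkene geometry is of no consequence later.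

Step 9
Reactants: 13 (2E,3R)-3-ArB-2-[(ArK)methylidene]cyclobutan-1-one
Product: 14 (2E,3S)-3-ArB-2-[(ArK)methylidene]-1-[(trimethylsilyl)ethynyl]cyclobutan-1-ol (both carbinol epimers)
Conditions: Me3SiC≡CH, n-BuLi, THF, −78 °C; then 13, −78 °C
Reagents that add atoms: ethynyltrimethylsilane, C#C[Si](C)(C)C
Why: 1,2-Addition of the lithium acetylide to the strained ketone should give the tertiary alkynyl carbinol, whose carbinol centre is erased in step 10.

Step 10
Reactants: 14 (2E,3S)-3-ArB-2-[(ArK)methylidene]-1-[(trimethylsilyl)ethynyl]cyclobutan-1-ol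
Product: 15 (R)-{4-ArB-2-[(trimethylsilyl)ethynyl]cyclobut-1-en-1-yl}(ArK)methanone
Conditions: pyridinium chlorochromate (C5H5NH[CrO3Cl]), NaOAc, 4 Å MS, CH2Cl2, rt
Reagents that add atoms: pyridinium chlorochromate, [O-][Cr](=O)(=O)Cl.c1cc[nH+]cc1 (supplies the ketone oxygen)
Why: Babler–Dauben oxidative transposition: the tertiary allylic chromate ester should undergo a [3,3]-shift to the benzylic carbon and be oxidised there, moving the double bond into the ring and leaving C4 acylated and C1 alkynylated.

Step 11
Reactants: 15 (R)-{4-ArB-2-[(trimethylsilyl)ethynyl]cyclobut-1-en-1-yl}(ArK)methanone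
Product: 17 [(1R,2R,4S)-4-ArB-2-ethynyl-2-methylcyclobutyl](ArK)methanone, via silylalkyne adduct 16 (not isolated)
Conditions: MeLi, CuI, Et2O/THF, −30 °C; BF3·OEt2, then 15, −78 to −40 °C; then K2CO3, MeOH, rt
Reagents that add atoms: methyllithium, [Li]C
Why: Conjugate addition of BF3-activated methylcopper, a reagent known to add 1,4 rather than 1,6 to acceptor-substituted enynes, should deliver the methyl group to C1 anti to the C5 aryl group (quaternary centre with methyl trans and alkynyl cis to ArB), after which carbonate/methanol removes the alkyne silyl group and equilibrates C4 to the epimer with the aroyl group trans to ArB.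

Step 12
Reactants: 17 [(1R,2R,4S)-4-ArB-2-ethynyl-2-methylcyclobutyl](ArK)methanone
Product: 18 {(1R,2R,4S)-4-ArB-2-methyl-2-[(E)-2-(tributylstannyl)ethenyl]cyclobutyl}(ArK)methanone
Conditions: Bu3SnH, PdCl2(PPh3)2 (2 mol %), THF, 0 °C
Reagents that add atoms: tributyltin hydride, CCCC[SnH](CCCC)CCCC
Why: Palladium-catalysed syn-hydrostannylation of the terminal alkyne should place tin at the unhindered terminus, the quaternary carbon blocking the other, and give the (E)-alkenylstannane.

Step 13
Reactants: 19 1-(2,4-dihydroxyphenyl)ethan-1-one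
Product: 20 1-(2,4-dihydroxy-3-iodophenyl)ethan-1-one
Conditions: I2, HIO3, EtOH/H2O, 35 °C
Reagents that add atoms: iodine, II; iodic acid, O[I](=O)=O
Why: Electrophilic aromatic iodination should again select the position flanked by both hydroxyl groups, which becomes the attachment carbon of ring ArC.

Step 14
Reactants: 20 1-(2,4-dihydroxy-3-iodophenyl)ethan-1-one
Product: 21 1-[3-iodo-2,4-bis(methoxymethoxy)phenyl]ethan-1-one
Conditions: NaH, MOMCl, DMF, 0 °C to rt
Reagents that add atoms: chloromethyl methyl ether, COCCl
Why: Williamson O-alkylation (MOM protection) of both phenoxides should give the base-stable bis-acetal needed for the condensation and coupling steps.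

Step 15
Reactants: 21 1-[3-iodo-2,4-bis(methoxymethoxy)phenyl]ethan-1-one; 22 4-(methoxymethoxy)benzaldehyde
Product: 23 (E)-1-[3-iodo-2,4-bis(methoxymethoxy)phenyl]-3-[4-(methoxymethoxy)phenyl]prop-2-en-1-one
Conditions: KOH, EtOH, rt
Reagents that add atoms: none
Why: Claisen–Schmidt condensation of the methyl ketone enolate with the non-enolisable aldehyde should give the (E)-chalcone, the aryl iodide and MOM ethers being inert to hydroxide.

Step 16
Reactants: 18 {(1R,2R,4S)-4-ArB-2-methyl-2-[(E)-2-(tributylstannyl)ethenyl]cyclobutyl}(ArK)methanone; 23 iodochalcone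
Product: 24 {(1R,2S,4S)-4-ArB-2-methyl-2-[(E)-2-(ArC)ethenyl]cyclobutyl}(ArK)methanone
Conditions: Pd2(dba)3, AsPh3, CuI, NMP, rt to 40 °C
Reagents that add atoms: none
Why: Stille coupling (copper co-catalysis, weakly donating arsine ligand, near room temperature) should join the alkenylstannane to the hindered aryl iodide with retention of the (E)-geometry under conditions too mild to ionise the cyclobutane.

Step 17
Reactants: 24 {(1R,2S,4S)-4-ArB-2-methyl-2-[(E)-2-(ArC)ethenyl]cyclobutyl}(ArK)methanone
Product: 25 [(1R,2S,6S)-6-ArB-2-ArC-4-methylcyclohex-3-en-1-yl](ArK)methanone (heptakis-MOM ether of the target; 3S,4R,5S in the C1–C6 labels)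
Conditions: Pd2(dba)3 (5 mol %), dppe (12 mol %), Zn(OTf)2 (20 mol %), THF, 50 °C
Reagents that add atoms: none
Why: Proposed new method: zerovalent palladium binds the styryl alkene anti to the strained allylic C1–C4 bond and ionises it with inversion at C1, the zinc-chelated aryl ketone enolate at C4 acting as leaving group, to give a zwitterionic π-allylpalladium enolate in which the enolate stays tethered through C5–C6 on the face opposite palladium, and attack of the enolate carbon on the distal allyl terminus C3, again anti to palladium, completes a net suprafacial 1,3-shift that moves the double bond to C1=C2. The closest known reaction types are the palladium-catalysed vinylcyclopropane-to-cyclopentene rearrangement, the palladium-catalysed opening of acceptor-substituted vinylcyclobutanes to 1,4-dipoles and Tsuji–Trost alkylation by ketone enolates, and the release of cyclobutane strain together with Lewis-acid chelation of the enolate is what should let a single ketone serve as the acceptor. The one ring formed is closed by 6-endo attack of the tethered enolate on the π-allyl terminus, the competing 4-exo attack at C1 merely regenerating 24. C3 is controlled by the quaternary C1 through the double inversion (styryl cis to ArB leads to 3S), C4 by the neighbouring C5 aryl group (aroyl trans to ArB, expected to be also the thermodynamic epimer), and C5 is carried through unchanged. The step needs cleavage of C1–C4 and not of the equally donor–acceptor-substituted C4–C5 bond, which the π-allyl requirement of palladium secures, and closure from the π-allyl isomer with the ring methylene anti and the aryl group syn, which the (E)-styryl geometry and the reversible return of the unproductive isomer secure.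

Step 18
Reactants: 25 [(1R,2S,6S)-6-ArB-2-ArC-4-methylcyclohex-3-en-1-yl](ArK)methanone
Product: 26 CNP0140882.1, {(1R,2S,6S)-6-(2,4-dihydroxyphenyl)-2-[2,6-dihydroxy-3-((E)-3-(4-hydroxyphenyl)prop-2-enoyl)phenyl]-4-methylcyclohex-3-en-1-yl}{2,4-dihydroxy-3-[(E)-3-methylbut-1-en-1-yl]phenyl}methanone
Conditions: HCl (3 M aq.), MeOH/THF, 40 °C
Reagents that add atoms: none
Why: Acid-catalysed transacetalisation in methanol should remove all seven MOM groups under conditions mild enough to leave the 2'-hydroxychalcone, the styrenic side chain and the C4 stereocentre untouched.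

Compound list
1 | 2,4-dihydroxybenzaldehyde | O=Cc1ccc(O)cc1O | starting material
2 | 2,4-bis(methoxymethoxy)benzaldehyde | O=Cc1ccc(OCOC)cc1OCOC | intermediate
3 | 1-ethenyl-2,4-bis(methoxymethoxy)benzene | C=Cc1ccc(OCOC)cc1OCOC | intermediate
4 | 3-ArB-2,2-dichlorocyclobutan-1-one (racemic) | O=C1CC(c2ccc(OCOC)cc2OCOC)C1(Cl)Cl | intermediate (not isolated)
5 | 3-ArB-cyclobutan-1-one | O=C1CC(c2ccc(OCOC)cc2OCOC)C1 | intermediate
6 | (S)-[(3-ArB-cyclobut-1-en-1-yl)oxy]trimethylsilane | C[Si](C)(C)OC1=C[C@@H](c2ccc(OCOC)cc2OCOC)C1 | intermediate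
7 | 2,4-dihydroxy-3-iodobenzaldehyde | O=Cc1ccc(O)c(I)c1O | intermediate
8 | 3-iodo-2,4-bis(methoxymethoxy)benzaldehyde | O=Cc1ccc(OCOC)c(I)c1OCOC | intermediate
9 | (E)-4,4,5,5-tetramethyl-2-(3-methylbut-1-en-1-yl)-1,3,2-dioxaborolane | CC(C)/C=C/B1OC(C)(C)C(C)(C)O1 | starting material
10 | 2,4-bis(methoxymethoxy)-3-[(E)-3-methylbut-1-en-1-yl]benzaldehyde | O=Cc1ccc(OCOC)c(/C=C/C(C)C)c1OCOC | intermediate
11 | (3S)-3-ArB-2-[hydroxy(ArK)methyl]cyclobutan-1-one (aldol adduct, mixture at C2 and the carbinol carbon) | O=C1C[C@H](c2ccc(OCOC)cc2OCOC)C1C(O)c1ccc(OCOC)c(/C=C/C(C)C)c1OCOC | intermediate (not isolated)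
12 | methanesulfonate of 11 | O=C1C[C@H](c2ccc(OCOC)cc2OCOC)C1C(OS(C)(=O)=O)c1ccc(OCOC)c(/C=C/C(C)C)c1OCOC | intermediate (not isolated)
13 | (2E,3R)-3-ArB-2-[(ArK)methylidene]cyclobutan-1-one | O=C1C[C@H](c2ccc(OCOC)cc2OCOC)/C1=C\c1ccc(OCOC)c(/C=C/C(C)C)c1OCOC | intermediate
14 | (2E,3S)-3-ArB-2-[(ArK)methylidene]-1-[(trimethylsilyl)ethynyl]cyclobutan-1-ol (both carbinol epimers, centre left open) | C[Si](C)(C)C#CC1(O)C[C@H](c2ccc(OCOC)cc2OCOC)/C1=C\c1ccc(OCOC)c(/C=C/C(C)C)c1OCOC | intermediate
15 | (R)-{4-ArB-2-[(trimethylsilyl)ethynyl]cyclobut-1-en-1-yl}(ArK)methanone | C[Si](C)(C)C#CC1=C(C(=O)c2ccc(OCOC)c(/C=C/C(C)C)c2OCOC)[C@@H](c2ccc(OCOC)cc2OCOC)C1 | intermediate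
16 | {(2R,4S)-4-ArB-2-methyl-2-[(trimethylsilyl)ethynyl]cyclobutyl}(ArK)methanone (both epimers at the aroyl-bearing carbon) | O=C(c1ccc(OCOC)c(/C=C/C(C)C)c1OCOC)C1[C@@H](c2ccc(OCOC)cc2OCOC)C[C@@]1(C)C#C[Si](C)(C)C | intermediate (not isolated)
17 | [(1R,2R,4S)-4-ArB-2-ethynyl-2-methylcyclobutyl](ArK)methanone | O=C(c1ccc(OCOC)c(/C=C/C(C)C)c1OCOC)[C@@H]1[C@@H](c2ccc(OCOC)cc2OCOC)C[C@@]1(C)C#C | intermediate
18 | {(1R,2R,4S)-4-ArB-2-methyl-2-[(E)-2-(tributylstannyl)ethenyl]cyclobutyl}(ArK)methanone | O=C(c1ccc(OCOC)c(/C=C/C(C)C)c1OCOC)[C@@H]1[C@@H](c2ccc(OCOC)cc2OCOC)C[C@@]1(C)/C=C/[Sn](CCCC)(CCCC)CCCC | intermediate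
19 | 1-(2,4-dihydroxyphenyl)ethan-1-one | CC(=O)c1ccc(O)cc1O | starting material
20 | 1-(2,4-dihydroxy-3-iodophenyl)ethan-1-one | CC(=O)c1ccc(O)c(I)c1O | intermediate
21 | 1-[3-iodo-2,4-bis(methoxymethoxy)phenyl]ethan-1-one | CC(=O)c1ccc(OCOC)c(I)c1OCOC | intermediate
22 | 4-(methoxymethoxy)benzaldehyde | O=Cc1ccc(OCOC)cc1 | starting material
23 | (E)-1-[3-iodo-2,4-bis(methoxymethoxy)phenyl]-3-[4-(methoxymethoxy)phenyl]prop-2-en-1-one | O=C(/C=C/c1ccc(OCOC)cc1)c1ccc(OCOC)c(I)c1OCOC | intermediate
24 | {(1R,2S,4S)-4-ArB-2-methyl-2-[(E)-2-(ArC)ethenyl]cyclobutyl}(ArK)methanone | O=C(c1ccc(OCOC)c(/C=C/C(C)C)c1OCOC)[C@@H]1[C@@H](c2ccc(OCOC)cc2OCOC)C[C@@]1(C)/C=C/c1c(OCOC)ccc(C(=O)/C=C/c2ccc(OCOC)cc2)c1OCOC | intermediate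
25 | [(1R,2S,6S)-6-ArB-2-ArC-4-methylcyclohex-3-en-1-yl](ArK)methanone | CC1=C[C@H](c2c(OCOC)ccc(C(=O)/C=C/c3ccc(OCOC)cc3)c2OCOC)[C@H](C(=O)c2ccc(OCOC)c(/C=C/C(C)C)c2OCOC)[C@@H](c2ccc(OCOC)cc2OCOC)C1 | intermediate
26 | CNP0140882.1 | CC1=C[C@H](c2c(O)ccc(C(=O)/C=C/c3ccc(O)cc3)c2O)[C@H](C(=O)c2ccc(O)c(/C=C/C(C)C)c2O)[C@@H](c2ccc(O)cc2O)C1 | target

Total step count: 18.
Longest linear sequence: 12 steps (steps 1, 2, 3, 4, 8, 9, 10, 11, 12, 16, 17, 18) from compound 1.

Steps most likely to fail

1. Step 17 (proposed new method). The C1–C4 bond may fail to ionise because a single ketone enolate is a poor leaving group for zerovalent palladium. The π-allyl intermediate may instead lose a β-hydrogen and give a ring-opened diene. Stereochemical fidelity may leak through π-allyl face exchange, or through cycloreversion to chalcone and diene followed by unselective recombination. The fallback uses known chemistry and no metal: the classical thermal vinylcyclobutane-to-cyclohexene rearrangement. It sets out from 24, heated in degassed o-dichlorobenzene at about 140 °C with BHT. The weakest ring bond, C1–C4, should homolyse to an α-keto radical and an aryl-conjugated allyl radical, which recombine at C3 in a predominantly suprafacial 1,3-shift that uses the same C1-to-C3 relationship. It comes back at 25 and makes no new compound (F0).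

2. Step 11. Methyl transfer may go to the alkyne terminus (1,6-addition with allene formation) instead of C1, addition to the tetrasubstituted ring alkene may not occur, or the methyl group may be delivered from the aryl-bearing face. The fallback replaces the alkyne handle by a tin-blocked alkene, so that no open 1,6-terminus exists and the hydrostannylation is no longer needed. It sets out from 13. (E)-2-(Tributylstannyl)ethenyllithium, from (E)-1,2-bis(tributylstannyl)ethene and n-BuLi, adds to the ketone to give the stannylvinyl carbinol F1. Non-acidic oxidative transposition (IBX, DMSO) then gives the stannyl dienone F2. BF3-activated methylcopper adds at C1, the δ-carbon being shielded by the Bu3Sn group, and equilibration at C4 (K2CO3, MeOH) gives the alkenylstannane. The route is rejoined at 18.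

3. Step 10. The doubly activated tertiary alcohol may ionise under the acidic chromium reagent (elimination, or Meyer–Schuster-type isomerisation of the propargylic alcohol), the electron-rich arenes may be oxidised, or MOM groups may be lost. The fallback splits the step into a redox-neutral 1,3-hydroxyl shift and a neutral oxidation. It sets out from 14. Catalytic Ph3SiOReO3 (Et2O, 0 °C) equilibrates it with the secondary allylic alcohol F3, which MnO2 present in the same flask oxidises as it forms and so drains the equilibrium. It comes back at 15.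

Further compounds
F0 | step 17 | none | none
F1 | step 11 | (2E,3S)-3-ArB-2-[(ArK)methylidene]-1-[(E)-2-(tributylstannyl)ethenyl]cyclobutan-1-ol (both carbinol epimers) | CCCC[Sn](CCCC)(CCCC)/C=C/C1(O)C[C@H](c2ccc(OCOC)cc2OCOC)/C1=C\c1ccc(OCOC)c(/C=C/C(C)C)c1OCOC
F2 | step 11 | (R)-{4-ArB-2-[(E)-2-(tributylstannyl)ethenyl]cyclobut-1-en-1-yl}(ArK)methanone | CCCC[Sn](CCCC)(CCCC)/C=C/C1=C(C(=O)c2ccc(OCOC)c(/C=C/C(C)C)c2OCOC)[C@@H](c2ccc(OCOC)cc2OCOC)C1
F3 | step 10 | {(4S)-4-ArB-2-[(trimethylsilyl)ethynyl]cyclobut-1-en-1-yl}(ArK)methanol (both carbinol epimers) | C[Si](C)(C)C#CC1=C(C(O)c2ccc(OCOC)c(/C=C/C(C)C)c2OCOC)[C@@H](c2ccc(OCOC)cc2OCOC)C1
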